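**Plan**

- Retrosynthesis: the tetrahydrofuran (O1, C2–C5) carries a CH2OH arm on C3 and on C4. The C4 arm is traced back to CH2I and the C3–C4 bond is cut, so that C3 with its CH2O carbon becomes an oxirane and C4 with its CH2 becomes a vinyl group, both on the benzylic carbons C2 and C5 of a bis(benzylic) ether.
- The ether is cut at one C–O bond into an (S)-1-arylallyl alkoxide and an (E)-3-arylallyl carbonate. Both come from one racemic 1-arylallyl alcohol, which is cut at the vinyl–carbinol bond into vinylmagnesium bromide and O-benzylsyringaldehyde.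
- Forward: benzylation, vinyl addition, lipase resolution of one portion, 1,3-transposition and carbonate formation on the other, iridium-catalysed branched etherification to the meso diene, mono-epoxidation. The only ring, the tetrahydrofuran, is then closed by radical C3–C4 bond formation; iodide-to-oxygen exchange and debenzylation finish.
- Stereochemistry: the cis aryls on C2/C5 come from the resolved (S)-alcohol plus the catalyst-set opposite C–O centre (meso ether). C3 and C4 are set in the cyclisation by a chair-like 5-exo transition state (arms cis to each other, trans to the aryls). The oxirane configuration is erased, and because the target is meso the racemic intermediates 12–17 lose nothing.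

Key step: step 8

Assumption: the phosphoramidite enantiomer is taken to be the one that delivers the (R) C–O centre from the (E)-carbonate.

**Route**

Step 1
Reactants: 1 syringaldehyde (4-hydroxy-3,5-dimethoxybenzaldehyde); 2 benzyl bromide
Product: 3 4-(benzyloxy)-3,5-dimethoxybenzaldehyde
Conditions: K2CO3, DMF, 60 °C
Reagents that add atoms: none
Why: Williamson ether synthesis; the phenoxide, although flanked by two methoxy groups, is alkylated cleanly by the reactive benzylic bromide, and the benzyl ether survives every later step until hydrogenolysis.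

Step 2
Reactants: 3 4-(benzyloxy)-3,5-dimethoxybenzaldehyde; 4 vinylmagnesium bromide
Product: 5 rac-1-[4-(benzyloxy)-3,5-dimethoxyphenyl]prop-2-en-1-ol
Conditions: THF, −78 → 0 °C; aq. NH4Cl
Reagents that add atoms: none
Why: Grignard 1,2-addition to a non-enolisable aryl aldehyde gives the racemic allylic alcohol, which feeds both halves of the ether.

Step 3
Reactants: 5 rac-1-[4-(benzyloxy)-3,5-dimethoxyphenyl]prop-2-en-1-ol
Product: 6 (S)-1-[4-(benzyloxy)-3,5-dimethoxyphenyl]prop-2-en-1-ol
Conditions: Novozym 435 (immobilised Candida antarctica lipase B), vinyl acetate, MTBE, 30 °C, stopped near half conversion; chromatography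
Reagents that add atoms: none
Why: Lipase-catalysed kinetic resolution by irreversible transesterification; by the empirical rule for secondary carbinols with one large (aryl) and one medium (vinyl) group the (R)-enantiomer should be acylated and separated as its acetate, leaving (S)-alcohol 6, whose stereocentre becomes one benzylic carbon of the ring.

Step 4
Reactants: 5 rac-1-[4-(benzyloxy)-3,5-dimethoxyphenyl]prop-2-en-1-ol
Product: 7 (E)-3-[4-(benzyloxy)-3,5-dimethoxyphenyl]prop-2-en-1-ol
Conditions: O3ReOSiPh3 (2 mol %), Et2O, 0 °C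
Reagents that add atoms: none
Why: Rhenium-oxo-catalysed 1,3-transposition of an allylic alcohol ([3,3] shift of the allyl perrhenate) runs downhill to the aryl-conjugated (E)-isomer, and since the stereocentre is erased the racemic alcohol serves as it is.

Step 5
Reactants: 7 (E)-3-[4-(benzyloxy)-3,5-dimethoxyphenyl]prop-2-en-1-ol
Product: 8 (E)-3-[4-(benzyloxy)-3,5-dimethoxyphenyl]prop-2-en-1-yl tert-butyl carbonate
Conditions: Boc2O, Bu4NHSO4 (cat.), 30% aq. NaOH, CH2Cl2, 0 °C → rt
Reagents that add atoms: di-tert-butyl dicarbonate, CC(C)(C)OC(=O)OC(=O)OC(C)(C)C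
Why: Phase-transfer O-acylation of a primary alcohol gives the allylic carbonate; the tert-butyl carbonate is chosen because the tert-butoxide it releases does not compete as a nucleophile in step 6.

Step 6
Reactants: 6 (S)-1-[4-(benzyloxy)-3,5-dimethoxyphenyl]prop-2-en-1-ol; 8 (E)-3-[4-(benzyloxy)-3,5-dimethoxyphenyl]prop-2-en-1-yl tert-butyl carbonate
Product: 11 meso-(1R,1'S)-bis{1-[4-(benzyloxy)-3,5-dimethoxyphenyl]prop-2-en-1-yl} ether, via lithium (S)-alkoxide 9 (not isolated), via cuprous (S)-alkoxide 10 (not isolated)
Conditions: 6, LiN(SiMe3)2, THF, 0 °C; CuI (1 equiv), rt; then 8, [Ir(cod)Cl]2 (2 mol %), O,O'-(1,1'-binaphthyl-2,2'-diyl) N,N-bis(1-phenylethyl)phosphoramidite (4 mol %; all-like diastereomer, as the enantiomer that gives meso-11; pre-activated with n-PrNH2), THF, rt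
Reagents that add atoms: none
Why: Iridium-catalysed asymmetric allylic etherification with a cuprous alkoxide; outer-sphere attack at the aryl-bearing terminus of the allyliridium gives the branched ether, the catalyst (not the alkoxide) sets the new C–O centre as (R), and the (S) centre of 6 is untouched, so the (R,S) pairing is the meso diene.

Step 7
Reactants: 11 meso-(1R,1'S)-bis{1-[4-(benzyloxy)-3,5-dimethoxyphenyl]prop-2-en-1-yl} ether
Product: 12 rac-{[4-(benzyloxy)-3,5-dimethoxyphenyl](oxiran-2-yl)methyl} {1-[4-(benzyloxy)-3,5-dimethoxyphenyl]prop-2-en-1-yl} ether (benzylic carbons as in 11; both epimers at the oxirane carbon)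
Conditions: mCPBA (1.0 equiv), NaHCO3, CH2Cl2, 0 °C → rt, stopped at partial conversion; unreacted 11 recycled
Reagents that add atoms: mCPBA, OOC(=O)c1cccc(Cl)c1
Why: Prilezhaev epoxidation of one of the two enantiotopic vinyl groups desymmetrises the meso diene to a racemate; neither facial nor enantiotopic selectivity is needed, because the oxirane stereocentre is destroyed in step 8 and both enantiomers lead to the same meso target.

Step 8
Reactants: 12 rac-{[4-(benzyloxy)-3,5-dimethoxyphenyl](oxiran-2-yl)methyl} {1-[4-(benzyloxy)-3,5-dimethoxyphenyl]prop-2-en-1-yl} ether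
Product: 16 rac-[(2S,3R,4R,5R)-2,5-bis[4-(benzyloxy)-3,5-dimethoxyphenyl]-4-(iodomethyl)tetrahydrofuran-3-yl]methanol, via titanoxy C3 radical 13 (not isolated), via cyclised primary radical 14 (not isolated), via bis-titanium species 15 (not isolated)
Conditions: Cp2TiCl2 (2.5 equiv), Zn dust, THF, rt; 12 added over 30 min; then I2, THF, −20 → 0 °C; aq. NaH2PO4/Na2S2O3
Reagents that add atoms: iodine, II
Why: Cp2TiCl (trivalent titanium, a one-electron donor) cleaves the oxirane C3–O bond to the secondary C3 radical 13 that keeps a titanium-bound CH2O arm; 13 adds 5-exo-trig to the inner carbon of the vinyl group, which closes the tetrahydrofuran through the new C3–C4 bond and leaves primary radical 14, and a second Cp2TiCl captures 14 as alkyltitanium 15, which I2 converts to the CH2I group. The closest known reaction type is the titanocene-mediated reductive epoxide opening with 5-exo cyclisation of aryl(oxiranyl)methyl allyl ethers to 2-aryl-3-(hydroxymethyl)tetrahydrofurans, including halogen quench of the cyclised alkyltitanium. C4 is controlled by the chair-like transition state in which the C2 and C5 aryl groups, already cis through the meso ether, are both pseudo-equatorial, so the new CH2 arm ends trans to both aryls. C3 is controlled at the planar radical, which turns its CH2OTi arm anti to the C2 aryl and cis to the forming CH2 arm (the usual 1,5-cis preference of 1-substituted 5-hexenyl radicals); since the oxirane configuration is lost in 13, both epimers of 12 converge. The step needs cleavage at C3 rather than at CH2 (secured by the preference for the more substituted radical), ring closure faster than titanium capture and β-elimination of 13 (secured by the fast 3-oxa-5-hexenyl cyclisation with both aryls equatorial) and titanium capture of 14 faster than hydrogen abstraction from THF (secured by the excess of Cp2TiCl).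

Step 9
Reactants: 16 rac-[(2S,3R,4R,5R)-2,5-bis[4-(benzyloxy)-3,5-dimethoxyphenyl]-4-(iodomethyl)tetrahydrofuran-3-yl]methanol
Product: 17 rac-[(2S,3R,4R,5R)-2,5-bis[4-(benzyloxy)-3,5-dimethoxyphenyl]-4-(iodomethyl)tetrahydrofuran-3-yl]methyl acetate
Conditions: Ac2O, pyridine, DMAP (cat.), CH2Cl2, 0 °C
Reagents that add atoms: acetic anhydride, CC(=O)OC(C)=O
Why: Acylation of the primary alcohol, done directly on crude 16, blocks the hydroxyl that would otherwise displace the cis CH2I group and close a bicyclic ether.

Step 10
Reactants: 17 rac-[(2S,3R,4R,5R)-2,5-bis[4-(benzyloxy)-3,5-dimethoxyphenyl]-4-(iodomethyl)tetrahydrofuran-3-yl]methyl acetate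
Product: 18 meso-[(2S,3R,4S,5R)-2,5-bis[4-(benzyloxy)-3,5-dimethoxyphenyl]tetrahydrofuran-3,4-diyl]bis(methylene) diacetate
Conditions: CsOAc, DMF, 60 °C
Reagents that add atoms: caesium acetate, CC(=O)[O-].[Cs+]
Why: SN2 displacement of the primary iodide by the weakly basic acetate ion puts oxygen on the C4 arm without touching a stereocentre and restores the mirror symmetry.

Step 11
Reactants: 18 meso-[(2S,3R,4S,5R)-2,5-bis[4-(benzyloxy)-3,5-dimethoxyphenyl]tetrahydrofuran-3,4-diyl]bis(methylene) diacetate
Product: 19 meso-[(2S,3R,4S,5R)-2,5-bis[4-(benzyloxy)-3,5-dimethoxyphenyl]tetrahydrofuran-3,4-diyl]dimethanol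
Conditions: K2CO3 (cat.), MeOH, rt
Reagents that add atoms: none
Why: Base-catalysed transesterification to methyl acetate frees both primary alcohols under conditions that leave the benzylic ring ether and the aryl benzyl ethers alone.

Step 12
Reactants: 19 meso-[(2S,3R,4S,5R)-2,5-bis[4-(benzyloxy)-3,5-dimethoxyphenyl]tetrahydrofuran-3,4-diyl]dimethanol
Product: 20 4,4'-[(2S,3R,4S,5R)-3,4-bis(hydroxymethyl)tetrahydrofuran-2,5-diyl]bis(2,6-dimethoxyphenol) (CNP0170897.5)
Conditions: H2 (1 atm), 10% Pd/C, EtOAc–MeOH, rt, stopped at full debenzylation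
Reagents that add atoms: none
Why: Catalytic hydrogenolysis cleaves the two aryl benzyl ethers much faster than the ring benzylic C–O bonds, so brief exposure at ambient pressure should free both phenols and give the target.

**Compound list**

1 | syringaldehyde | COc1cc(C=O)cc(OC)c1O | starting material
2 | benzyl bromide | BrCc1ccccc1 | starting material
3 | 4-(benzyloxy)-3,5-dimethoxybenzaldehyde | COc1cc(C=O)cc(OC)c1OCc1ccccc1 | intermediate
4 | vinylmagnesium bromide | C=C[Mg]Br | starting material
5 | rac-1-[4-(benzyloxy)-3,5-dimethoxyphenyl]prop-2-en-1-ol | COc1cc(C(O)C=C)cc(OC)c1OCc1ccccc1 | intermediate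
6 | (S)-1-[4-(benzyloxy)-3,5-dimethoxyphenyl]prop-2-en-1-ol | COc1cc([C@@H](O)C=C)cc(OC)c1OCc1ccccc1 | intermediate
7 | (E)-3-[4-(benzyloxy)-3,5-dimethoxyphenyl]prop-2-en-1-ol | COc1cc(/C=C/CO)cc(OC)c1OCc1ccccc1 | intermediate
8 | (E)-3-[4-(benzyloxy)-3,5-dimethoxyphenyl]prop-2-en-1-yl tert-butyl carbonate | COc1cc(/C=C/COC(=O)OC(C)(C)C)cc(OC)c1OCc1ccccc1 | intermediate
9 | lithium alkoxide of 6 | COc1cc([C@@H](O[Li])C=C)cc(OC)c1OCc1ccccc1 | intermediate
10 | cuprous alkoxide of 6 | COc1cc([C@@H](O[Cu])C=C)cc(OC)c1OCc1ccccc1 | intermediate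
11 | meso-(1R,1'S)-bis{1-[4-(benzyloxy)-3,5-dimethoxyphenyl]prop-2-en-1-yl} ether | COc1cc([C@H](C=C)O[C@@H](c2cc(OC)c(OCc3ccccc3)c(OC)c2)C=C)cc(OC)c1OCc1ccccc1 | intermediate
12 | mono-epoxide of 11: {aryl(oxiran-2-yl)methyl} (1-arylallyl) ether, aryl = 4-(benzyloxy)-3,5-dimethoxyphenyl; racemic, one enantiomer drawn; oxirane carbon left open because both epimers are present | COc1cc([C@H](C2CO2)O[C@@H](c2cc(OC)c(OCc3ccccc3)c(OC)c2)C=C)cc(OC)c1OCc1ccccc1 | intermediate
13 | C3 radical with Cp2Ti(Cl)O–CH2 arm from opening of 12 (Cp written as σ-C5H5 in the SMILES) | COc1cc([C@H]([CH]CO[Ti](Cl)(C2C=CC=C2)C2C=CC=C2)O[C@@H](c2cc(OC)c(OCc3ccccc3)c(OC)c2)C=C)cc(OC)c1OCc1ccccc1 | intermediate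
14 | cyclised tetrahydrofuran with primary CH2 radical on C4 and Cp2Ti(Cl)O–CH2 arm on C3 | COc1cc([C@H]2O[C@@H](c3cc(OC)c(OCc4ccccc4)c(OC)c3)[C@H]([CH2])[C@@H]2CO[Ti](Cl)(C2C=CC=C2)C2C=CC=C2)cc(OC)c1OCc1ccccc1 | intermediate
15 | bis-titanium species: C4–CH2–Ti(Cl)Cp2 and C3–CH2–O–Ti(Cl)Cp2 | COc1cc([C@H]2O[C@@H](c3cc(OC)c(OCc4ccccc4)c(OC)c3)[C@H](C[Ti](Cl)(C3C=CC=C3)C3C=CC=C3)[C@@H]2CO[Ti](Cl)(C2C=CC=C2)C2C=CC=C2)cc(OC)c1OCc1ccccc1 | intermediate
16 | rac-[(2S,3R,4R,5R)-2,5-bis[4-(benzyloxy)-3,5-dimethoxyphenyl]-4-(iodomethyl)tetrahydrofuran-3-yl]methanol (aryls cis; CH2OH and CH2I cis to each other, trans to the aryls) | COc1cc([C@H]2O[C@@H](c3cc(OC)c(OCc4ccccc4)c(OC)c3)[C@H](CI)[C@@H]2CO)cc(OC)c1OCc1ccccc1 | intermediate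
17 | rac-[(2S,3R,4R,5R)-2,5-bis[4-(benzyloxy)-3,5-dimethoxyphenyl]-4-(iodomethyl)tetrahydrofuran-3-yl]methyl acetate | COc1cc([C@H]2O[C@@H](c3cc(OC)c(OCc4ccccc4)c(OC)c3)[C@H](CI)[C@@H]2COC(C)=O)cc(OC)c1OCc1ccccc1 | intermediate
18 | meso-[(2S,3R,4S,5R)-2,5-bis[4-(benzyloxy)-3,5-dimethoxyphenyl]tetrahydrofuran-3,4-diyl]bis(methylene) diacetate | COc1cc([C@H]2O[C@@H](c3cc(OC)c(OCc4ccccc4)c(OC)c3)[C@H](COC(C)=O)[C@@H]2COC(C)=O)cc(OC)c1OCc1ccccc1 | intermediate
19 | meso-[(2S,3R,4S,5R)-2,5-bis[4-(benzyloxy)-3,5-dimethoxyphenyl]tetrahydrofuran-3,4-diyl]dimethanol | COc1cc([C@H]2O[C@@H](c3cc(OC)c(OCc4ccccc4)c(OC)c3)[C@H](CO)[C@@H]2CO)cc(OC)c1OCc1ccccc1 | intermediate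
20 | 4,4'-[(2S,3R,4S,5R)-3,4-bis(hydroxymethyl)tetrahydrofuran-2,5-diyl]bis(2,6-dimethoxyphenol), meso | COc1cc([C@H]2O[C@@H](c3cc(OC)c(O)c(OC)c3)[C@H](CO)[C@@H]2CO)cc(OC)c1O | target

**Count**

Total steps: 12. Longest linear sequence: 11 (steps 1, 2, 4, 5, 6, 7, 8, 9, 10, 11, 12); step 3 is the side branch that joins at step 6.

**Steps most likely to fail, with fallbacks**

Step 8. The risk is that radical 13 is captured by titanium before it cyclises and then loses its β-oxygen, or that primary radical 14 takes a hydrogen atom from THF, or that the new iodide is attacked in the flask by the neighbouring titanium alkoxide; each path costs the CH2I arm. The fallback keeps the same C3–C4 closure but uses an acceptor for which every way of ending the radical sequence is productive. It sets out from 12: cross-metathesis with vinylboronic acid pinacol ester (second-generation Grubbs catalyst, CH2Cl2, 40 °C) should give the (E)-alkenyl pinacol boronate of 12 F1. Treating this with Cp2TiCl under the conditions of step 8, without iodine, should open the oxirane and close the ring onto the better acceptor. The resulting α-boryl radical ends as a CH2B group whether it is reduced by titanium and protonated or abstracts hydrogen from THF, giving the 3-(hydroxymethyl)-4-(pinacolborylmethyl)tetrahydrofuran F2 with the same chair-controlled configuration. Oxidation with NaBO3·4H2O in THF–H2O converts the C–B bond into C–OH and returns to the route at diol 19, so steps 9–11 are not needed.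

Step 7. The risk is that the two equivalent, electron-poor allylic-ether alkenes react slowly and without preference for stopping after one oxidation, so that bis-epoxide and unchanged diene, or oxidation of the alkoxy-arenes, erode the mono-epoxide. The fallback introduces the oxirane before the ether is made. It sets out from 5: Sharpless kinetic resolution (Ti(OiPr)4, D-(−)-diisopropyl tartrate, t-BuOOH, 4 Å molecular sieves, CH2Cl2, −20 °C) should epoxidise the (S)-enantiomer to the erythro epoxy alcohol (R)-[4-(benzyloxy)-3,5-dimethoxyphenyl][(S)-oxiran-2-yl]methanol F3. The unreacted (R)-enantiomer of 5 is not wasted, since step 4 erases its stereocentre. The cuprous alkoxide of F3, formed at low temperature to hold back Payne rearrangement, is then coupled with carbonate 8 under the iridium conditions and ligand of step 6. This returns to the route at 12 as a single oxirane epimer and single enantiomer.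

Step 6. The risk is that the chiral catalyst fails to override the chiral secondary alkoxide (a mismatched pairing that lowers the meso to C2-symmetric ratio), or that attack drifts to the unsubstituted allyl terminus and gives the linear ether. The fallback replaces catalyst control by stereospecific substitution. It sets out from 5: the lipase acylation of step 3 (Novozym 435, vinyl acetate, MTBE), here stopped just short of half conversion so that the ester is the enantiopure component, gives (R)-1-[4-(benzyloxy)-3,5-dimethoxyphenyl]prop-2-en-1-yl acetate F4. Methanolysis (K2CO3, MeOH) gives (R)-1-[4-(benzyloxy)-3,5-dimethoxyphenyl]prop-2-en-1-ol F5, and Boc2O under the conditions of step 5 gives its branched tert-butyl carbonate F6. Rhodium-catalysed allylic etherification of F6 (RhCl(PPh3)3, P(OMe)3, THF, 0 °C → rt) with cuprous alkoxide 10 proceeds through a configurationally stable rhodium enyl with net retention and at the substituted carbon, so the (R) centre of F6 and the (S) centre of 10 return to the route at meso ether 11.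

**Further compounds**

F1 | step 8 | (E)-alkenyl pinacol boronate from cross-metathesis of 12 (racemic, both oxirane epimers) | COc1cc([C@H](C2CO2)O[C@@H](c2cc(OC)c(OCc3ccccc3)c(OC)c2)/C=C/B2OC(C)(C)C(C)(C)O2)cc(OC)c1OCc1ccccc1
F2 | step 8 | rac-2,5-cis-diaryl-3-(hydroxymethyl)-4-[(pinacolboryl)methyl]tetrahydrofuran, arms cis to each other and trans to the aryls | COc1cc([C@H]2O[C@@H](c3cc(OC)c(OCc4ccccc4)c(OC)c3)[C@H](CB3OC(C)(C)C(C)(C)O3)[C@@H]2CO)cc(OC)c1OCc1ccccc1
F3 | step 7 | (R)-[4-(benzyloxy)-3,5-dimethoxyphenyl][(S)-oxiran-2-yl]methanol | COc1cc([C@H]([C@@H]2CO2)O)cc(OC)c1OCc1ccccc1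
F4 | step 6 | (R)-1-[4-(benzyloxy)-3,5-dimethoxyphenyl]prop-2-en-1-yl acetate | COc1cc([C@H](OC(C)=O)C=C)cc(OC)c1OCc1ccccc1
F5 | step 6 | (R)-1-[4-(benzyloxy)-3,5-dimethoxyphenyl]prop-2-en-1-ol | COc1cc([C@H](O)C=C)cc(OC)c1OCc1ccccc1
F6 | step 6 | (R)-1-[4-(benzyloxy)-3,5-dimethoxyphenyl]prop-2-en-1-yl tert-butyl carbonate | COc1cc([C@H](OC(=O)OC(C)(C)C)C=C)cc(OC)c1OCc1ccccc1
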